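**Retrosynthetic overview**

- Numbering: upper flavan O1, C2, C3, C4, C4a–C8a with rings A (benzo), C (pyran) and B (aryl on C2); lower flavan the same atoms primed, with rings D, F and E. The strategy rests on C4: a doubly benzylic methine between C4a of ring A and C6' of ring D, equatorial on the all-equatorial 2,3-trans-3,4-trans ring C. On ring D it is flanked by oxygens at C5' and C7' (ortho) and O1' (para), which make a C4 cation easy to form.
- Disconnections, last first: C4–C4a (Friedel–Crafts attack of ring A on the C4 cation, closing ring C); C4–C6' (6'-lithiated 8'-bromo lower unit plus a C2–C3 aldehyde); O1–C2 (phenoxide opening of a trans-glycidate with inversion); the C2/C3 configurations (asymmetric epoxidation of a cinnamate).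
- Ring order: rings D, F and E arrive intact in (+)-gallocatechin and rings A and B are bought arenes. Ring C is the only ring made, in step 11. One hydrogenolysis then removes twelve benzyl ethers and the blocking bromine.

Key step: step 11

Assumption: 3,4,5-tris(benzyloxy)benzaldehyde is taken as a catalogue compound, and the L-configured Shi diacetate ketone of step 2 is made from L-sorbose in the same way as its D-fructose-derived enantiomer and is not counted as a step.

**Route**

Step 1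
Reactants: 1 3,4,5-tris(benzyloxy)benzaldehyde; 2 methyl (triphenylphosphoranylidene)acetate
Product: 3 methyl (E)-3-[3,4,5-tris(benzyloxy)phenyl]prop-2-enoate
Conditions: toluene, 90 °C
Reagents that add atoms: none
Why: Wittig olefination with an ester-stabilised ylide should give the (E)-enoate selectively, and the benzyl ethers are inert.

Step 2
Reactants: 3 methyl (E)-3-[3,4,5-tris(benzyloxy)phenyl]prop-2-enoate
Product: 4 methyl (2R,3S)-3-[3,4,5-tris(benzyloxy)phenyl]oxirane-2-carboxylate (trans-glycidate)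
Conditions: 1,2-O-isopropylidene-4,5-di-O-acetyl-β-L-erythro-2,3-hexodiulo-2,6-pyranose (ent-Shi diacetate ketone, 30 mol%), Oxone (2KHSO5·KHSO4·K2SO4), NaHCO3, Bu4NHSO4 (cat.), MeCN–1,4-dioxane/aq. Na2H2EDTA, 0 °C
Reagents that add atoms: potassium peroxymonosulfate (active component of Oxone), [K+].[O-]S(=O)(=O)OO
Why: Shi epoxidation with the ester-competent diacetate ketone transfers oxygen from the chiral dioxirane through a spiro transition state; the D-fructose-derived ketone gives (2S,3R)-glycidates from (E)-cinnamates, so its enantiomer should give the (2R,3S)-epoxide, fixing the future C3 and, after inversion in step 3, C2.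

Step 3
Reactants: 4 methyl (2R,3S)-3-[3,4,5-tris(benzyloxy)phenyl]oxirane-2-carboxylate; 5 3,5-bis(benzyloxy)phenol
Product: 6 methyl (2R,3R)-3-[3,5-bis(benzyloxy)phenoxy]-2-hydroxy-3-[3,4,5-tris(benzyloxy)phenyl]propanoate
Conditions: 5 (1.2 equiv), Cs2CO3 (0.2 equiv), DMF, 50 °C
Reagents that add atoms: none
Why: Base-catalysed SN2 opening of the trans-3-arylglycidate by the phenoxide should occur at the benzylic carbon, which carries charge development better than the ester-bearing carbon; inversion there (3S to 3R) gives the erythro aryloxy alcohol that corresponds to the 2,3-trans flavan and forms O1–C2.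

Step 4
Reactants: 6 methyl (2R,3R)-3-[3,5-bis(benzyloxy)phenoxy]-2-hydroxy-3-[3,4,5-tris(benzyloxy)phenyl]propanoate
Product: 7 methyl (2R,3R)-2-(benzyloxy)-3-[3,5-bis(benzyloxy)phenoxy]-3-[3,4,5-tris(benzyloxy)phenyl]propanoate
Conditions: BnBr, Ag2O, 4 Å MS, CH2Cl2, rt, dark
Reagents that add atoms: benzyl bromide, BrCc1ccccc1
Why: Silver-oxide-mediated Williamson (Purdie-type) etherification benzylates the α-hydroxy ester without a strong base, so enolisation and β-elimination of the aryloxide are avoided and both stereocentres stay untouched.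

Step 5
Reactants: 7 methyl (2R,3R)-2-(benzyloxy)-3-[3,5-bis(benzyloxy)phenoxy]-3-[3,4,5-tris(benzyloxy)phenyl]propanoate
Product: 8 (2R,3R)-2-(benzyloxy)-3-[3,5-bis(benzyloxy)phenoxy]-3-[3,4,5-tris(benzyloxy)phenyl]propanal
Conditions: i-Bu2AlH (1.1 equiv), CH2Cl2, −78 °C; aq. potassium sodium tartrate; used crude
Reagents that add atoms: none
Why: Partial reduction of an α-alkoxy ester with i-Bu2AlH at −78 °C should stop at the chelated aluminium hemiacetal, which releases the aldehyde only on work-up; the aldehyde is not chromatographed so the α-centre is not epimerised.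

Step 6
Reactants: 9 (+)-gallocatechin
Product: 10 5,7,3',4',5'-penta-O-benzyl-(+)-gallocatechin (free 3-OH)
Conditions: BnBr (5.5 equiv), K2CO3, DMF, 0 °C → rt, Ar
Reagents that add atoms: benzyl bromide, BrCc1ccccc1
Why: Williamson etherification with K2CO3 benzylates the five phenols but not the secondary alcohol, and the inert atmosphere protects the pyrogallol phenoxide from oxidation.

Step 7
Reactants: 10 5,7,3',4',5'-penta-O-benzyl-(+)-gallocatechin
Product: 11 3,5,7,3',4',5'-hexa-O-benzyl-(+)-gallocatechin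
Conditions: NaH, BnBr, Bu4NI (cat.), DMF, 0 °C → rt
Reagents that add atoms: benzyl bromide, BrCc1ccccc1
Why: Williamson etherification of the remaining secondary alcohol through its sodium alkoxide; no base-sensitive centre is left once the phenols are capped.

Step 8
Reactants: 11 3,5,7,3',4',5'-hexa-O-benzyl-(+)-gallocatechin
Product: 12 8-bromo-3,5,7,3',4',5'-hexa-O-benzyl-(+)-gallocatechin
Conditions: NBS (1.0 equiv), CH2Cl2, −78 °C → rt
Reagents that add atoms: N-bromosuccinimide, BrN1C(=O)CCC1=O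
Why: Electrophilic aromatic bromination goes to the phloroglucinol-type ring D, far more electron-rich than ring E or the benzyl groups, and C8 is the preferred site in 5,7-di-O-benzylflavans; the bromine will block this position later.

Step 9
Reactants: 12 8-bromo-3,5,7,3',4',5'-hexa-O-benzyl-(+)-gallocatechin
Product: 13 8-bromo-6-iodo-3,5,7,3',4',5'-hexa-O-benzyl-(+)-gallocatechin
Conditions: NIS (1.1 equiv), CF3CO2H (cat.), CH2Cl2–MeCN, 0 °C → rt
Reagents that add atoms: N-iodosuccinimide, IN1C(=O)CCC1=O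
Why: A second electrophilic halogenation takes the only free position of ring D (C6, ortho, ortho and para to three oxygens); iodine is chosen so that the next step can tell the two halogens apart.

Step 10
Reactants: 13 8-bromo-6-iodo-3,5,7,3',4',5'-hexa-O-benzyl-(+)-gallocatechin; 8 (2R,3R)-2-(benzyloxy)-3-[3,5-bis(benzyloxy)phenoxy]-3-[3,4,5-tris(benzyloxy)phenyl]propanal
Product: 15 open-chain C4 carbinol (both C4 epimers; full name in the compound list), via 8-bromo-6-lithio-3,5,7,3',4',5'-hexa-O-benzylgallocatechin 14 (not isolated)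
Conditions: 13, n-BuLi (1.0 equiv), THF, −78 °C; then 8, −78 → −40 °C; aq. NH4Cl; Et3N-buffered SiO2
Reagents that add atoms: none
Why: Iodine–lithium exchange is much faster than bromine–lithium exchange at −78 °C, so only C6' is metalated, and 1,2-addition of the aryllithium to the aldehyde forms C4–C6'; the carbinol centre forms unselectively, which is accepted because it is ionised in step 11.

Step 11
Reactants: 15 open-chain C4 carbinol (both C4 epimers)
Product: 17 dodeca-O-benzyl-8'-bromo derivative of the target, via ring-D-stabilised C4 benzylic cation 16 (not isolated)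
Conditions: Sc(OTf)3 (10 mol%), CH2Cl2 (0.005 M, slow addition of 15), 0 °C → rt
Reagents that add atoms: none
Why: Sc(OTf)3 binds the C4 hydroxyl and ionises either carbinol epimer to the same benzylic cation, whose charge is carried by ring D through the benzyloxy groups at C5' and C7' and the para oxygen O1'; an ortho carbon of the 3,5-bis(benzyloxy)phenoxy group on C2 (the future C4a, itself ortho/para to three oxygens) attacks C4, and loss of a proton restores ring A. The closest known reaction type is the acid-catalysed intramolecular Friedel–Crafts alkylation of 3-aryloxy-1-arylpropan-1-ols to 4-arylchromans, run here with a Lewis acid that turns benzylic alcohols into arene-alkylating agents. Ring C closes as a six-membered ring, 6-exo-trig with respect to the C4=C6' π bond of the cation (the C4a–C8a bond of the arene ends up inside the ring), through a chair-like transition state. The new stereocentre C4 is controlled by C3: allylic 1,3-strain with the ortho benzyloxy groups of ring D holds the C3–H bond in the plane of the cation, so C2 with its tethered ring A lies on one face and the C3 benzyloxy group on the other; bond formation from the C2 face leaves H3 and H4 trans-diaxial, that is ring D equatorial and 3,4-trans (4α), which is also the more stable all-equatorial isomer. The step needs chemoselectivity against five-membered (indane) closure by ring B, isochroman closure by the C3 benzyl group and intermolecular alkylation; the much higher nucleophilicity of ring A, the bromine blocking C8' and high dilution should secure it, and the two ortho carbons of ring A are equivalent by symmetry, so no regiochemical question arises.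

Step 12
Reactants: 17 dodeca-O-benzyl-8'-bromo derivative of the target
Product: 18 CNP0286965.2
Conditions: H2 (1 atm), Pd(OH)2/C, Et3N (2 equiv), THF–MeOH–H2O, rt
Reagents that add atoms: none
Why: Heterogeneous hydrogenolysis cleaves the twelve benzyl ethers and the aryl C–Br bond, while triethylamine traps HBr so that the acid-labile C4–C6' bond and the O1–C2 bond survive; no stereocentre is touched.

**Compound list**

1 | 3,4,5-tris(benzyloxy)benzaldehyde | O=Cc1cc(OCc2ccccc2)c(OCc2ccccc2)c(OCc2ccccc2)c1 | starting material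
2 | methyl (triphenylphosphoranylidene)acetate | COC(=O)C=P(c1ccccc1)(c1ccccc1)c1ccccc1 | starting material
3 | methyl (E)-3-[3,4,5-tris(benzyloxy)phenyl]prop-2-enoate | COC(=O)/C=C/c1cc(OCc2ccccc2)c(OCc2ccccc2)c(OCc2ccccc2)c1 | intermediate
4 | methyl (2R,3S)-3-[3,4,5-tris(benzyloxy)phenyl]oxirane-2-carboxylate | COC(=O)[C@@H]1O[C@H]1c1cc(OCc2ccccc2)c(OCc2ccccc2)c(OCc2ccccc2)c1 | intermediate
5 | 3,5-bis(benzyloxy)phenol | Oc1cc(OCc2ccccc2)cc(OCc2ccccc2)c1 | starting material
6 | methyl (2R,3R)-3-[3,5-bis(benzyloxy)phenoxy]-2-hydroxy-3-[3,4,5-tris(benzyloxy)phenyl]propanoate | COC(=O)[C@H](O)[C@H](Oc1cc(OCc2ccccc2)cc(OCc2ccccc2)c1)c1cc(OCc2ccccc2)c(OCc2ccccc2)c(OCc2ccccc2)c1 | intermediate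
7 | methyl (2R,3R)-2-(benzyloxy)-3-[3,5-bis(benzyloxy)phenoxy]-3-[3,4,5-tris(benzyloxy)phenyl]propanoate | COC(=O)[C@H](OCc1ccccc1)[C@H](Oc1cc(OCc2ccccc2)cc(OCc2ccccc2)c1)c1cc(OCc2ccccc2)c(OCc2ccccc2)c(OCc2ccccc2)c1 | intermediate
8 | (2R,3R)-2-(benzyloxy)-3-[3,5-bis(benzyloxy)phenoxy]-3-[3,4,5-tris(benzyloxy)phenyl]propanal | O=C[C@H](OCc1ccccc1)[C@H](Oc1cc(OCc2ccccc2)cc(OCc2ccccc2)c1)c1cc(OCc2ccccc2)c(OCc2ccccc2)c(OCc2ccccc2)c1 | intermediate
9 | (+)-gallocatechin, (2R,3S) | O[C@H]1Cc2c(O)cc(O)cc2O[C@@H]1c1cc(O)c(O)c(O)c1 | starting material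
10 | 5,7,3',4',5'-penta-O-benzyl-(+)-gallocatechin | O[C@H]1Cc2c(OCc3ccccc3)cc(OCc3ccccc3)cc2O[C@@H]1c1cc(OCc2ccccc2)c(OCc2ccccc2)c(OCc2ccccc2)c1 | intermediate
11 | 3,5,7,3',4',5'-hexa-O-benzyl-(+)-gallocatechin | c1ccccc1CO[C@H]1Cc2c(OCc3ccccc3)cc(OCc3ccccc3)cc2O[C@@H]1c1cc(OCc2ccccc2)c(OCc2ccccc2)c(OCc2ccccc2)c1 | intermediate
12 | 8-bromo-3,5,7,3',4',5'-hexa-O-benzyl-(+)-gallocatechin | c1ccccc1CO[C@H]1Cc2c(OCc3ccccc3)cc(OCc3ccccc3)c(Br)c2O[C@@H]1c1cc(OCc2ccccc2)c(OCc2ccccc2)c(OCc2ccccc2)c1 | intermediate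
13 | 8-bromo-6-iodo-3,5,7,3',4',5'-hexa-O-benzyl-(+)-gallocatechin | c1ccccc1CO[C@H]1Cc2c(OCc3ccccc3)c(I)c(OCc3ccccc3)c(Br)c2O[C@@H]1c1cc(OCc2ccccc2)c(OCc2ccccc2)c(OCc2ccccc2)c1 | intermediate
14 | 8-bromo-6-lithio-3,5,7,3',4',5'-hexa-O-benzylgallocatechin | c1ccccc1CO[C@H]1Cc2c(OCc3ccccc3)c([Li])c(OCc3ccccc3)c(Br)c2O[C@@H]1c1cc(OCc2ccccc2)c(OCc2ccccc2)c(OCc2ccccc2)c1 | intermediate
15 | (1RS,2S,3R)-2-(benzyloxy)-3-[3,5-bis(benzyloxy)phenoxy]-1-[(2R,3S)-3,5,7-tris(benzyloxy)-8-bromo-2-[3,4,5-tris(benzyloxy)phenyl]chroman-6-yl]-3-[3,4,5-tris(benzyloxy)phenyl]propan-1-ol (open-chain C4 carbinol: ring A ether on C2, benzyl ether on C3, lower unit on C4) | c1ccccc1COc1cc(OCc2ccccc2)cc(c1)O[C@H](c1cc(OCc2ccccc2)c(OCc2ccccc2)c(OCc2ccccc2)c1)[C@@H](OCc1ccccc1)C(O)c1c(OCc2ccccc2)c(Br)c2c(c1OCc1ccccc1)C[C@H](OCc1ccccc1)[C@@H](c1cc(OCc3ccccc3)c(OCc3ccccc3)c(OCc3ccccc3)c1)O2 | intermediate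
16 | C4 benzylic cation of 15, stabilised by ring D | c1ccccc1COc1cc(OCc2ccccc2)cc(c1)O[C@H](c1cc(OCc2ccccc2)c(OCc2ccccc2)c(OCc2ccccc2)c1)[C@@H](OCc1ccccc1)[CH+]c1c(OCc2ccccc2)c(Br)c2c(c1OCc1ccccc1)C[C@H](OCc1ccccc1)[C@@H](c1cc(OCc3ccccc3)c(OCc3ccccc3)c(OCc3ccccc3)c1)O2 | intermediate
17 | dodeca-O-benzyl-8'-bromo derivative of the target (upper unit 2,3-trans-3,4-trans) | c1ccccc1COc1cc(OCc2ccccc2)c2c(c1)O[C@H](c1cc(OCc3ccccc3)c(OCc3ccccc3)c(OCc3ccccc3)c1)[C@@H](OCc1ccccc1)[C@@H]2c1c(OCc2ccccc2)c(Br)c2c(c1OCc1ccccc1)C[C@H](OCc1ccccc1)[C@@H](c1cc(OCc3ccccc3)c(OCc3ccccc3)c(OCc3ccccc3)c1)O2 | intermediate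
18 | CNP0286965.2 | Oc1cc(O)c2c(c1)O[C@H](c1cc(O)c(O)c(O)c1)[C@@H](O)[C@@H]2c1c(O)cc2c(c1O)C[C@H](O)[C@@H](c1cc(O)c(O)c(O)c1)O2 | target

**Step count and risks**

Total step count: 12. Longest linear sequence: 8 steps (steps 1–5, 10, 11 and 12, from compound 1); the lower-unit branch takes 7 (steps 6–9, 10, 11 and 12).

Steps most likely to fail:

1. Step 11. Ring A may attack the wrong face of the C4 cation (3,4-cis epimer), a second molecule may be alkylated at ring A instead (oligomers), or the cation may lose the C3 proton to an enol ether. The fallback forms the interflavan bond C4–C6' last instead of C4–C4a, by Lewis-acid union of a C4-activated flavan with the C8-blocked nucleophile. It sets out from 10 and 12. DDQ oxidation of 10 in CH2Cl2 in the presence of 2-ethoxyethanol should give 5,7,3',4',5'-penta-O-benzyl-4β-(2-ethoxyethoxy)-(+)-gallocatechin F1 (the C4 configuration is immaterial). NaH and BnBr in DMF should give 3,5,7,3',4',5'-hexa-O-benzyl-4β-(2-ethoxyethoxy)-(+)-gallocatechin F2. TMSOTf (cat.) in CH2Cl2 at −78 °C with an excess of 12 should ionise F2 to the flavan-4-yl cation, which C6 of 12 attacks on the face away from the C3 benzyloxy group. This comes back to the route at 17.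

2. Step 3. SN2 attack at the benzylic carbon may be slow, so that attack of the phenoxide on the ester carbonyl, ionisation of the epoxide with loss of inversion, or C-alkylation of the ambident phenoxide competes. The fallback removes the ester and opens a 2,3-epoxy alcohol under strongly basic aqueous conditions, where direct attack of aryloxides at C3 of 3-arylglycidols is the rule. It sets out from 3 and comes back at 8, so it also replaces steps 2, 4 and 5:
   - i-Bu2AlH in CH2Cl2 at −78 °C should give (E)-3-[3,4,5-tris(benzyloxy)phenyl]prop-2-en-1-ol F3.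
   - Sharpless asymmetric epoxidation (Ti(OiPr)4, L-(+)-diethyl tartrate, t-BuOOH, 4 Å MS, CH2Cl2, −20 °C) should give [(2S,3S)-3-[3,4,5-tris(benzyloxy)phenyl]oxiran-2-yl]methanol F4.
   - Phenol 5 with NaOH in water–1,4-dioxane at 70 °C should open F4 at C3 with inversion to (2S,3R)-3-[3,5-bis(benzyloxy)phenoxy]-3-[3,4,5-tris(benzyloxy)phenyl]propane-1,2-diol F5.
   - TBDPSCl and imidazole should silylate the primary hydroxyl to (2S,3R)-1-(tert-butyldiphenylsilyloxy)-3-[3,5-bis(benzyloxy)phenoxy]-3-[3,4,5-tris(benzyloxy)phenyl]propan-2-ol F6.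
   - NaH and BnBr should give the 2-O-benzyl ether of F6, (2S,3R)-2-(benzyloxy)-1-(tert-butyldiphenylsilyloxy)-3-[3,5-bis(benzyloxy)phenoxy]-3-[3,4,5-tris(benzyloxy)phenyl]propane F7.
   - Bu4NF in THF should free (2S,3R)-2-(benzyloxy)-3-[3,5-bis(benzyloxy)phenoxy]-3-[3,4,5-tris(benzyloxy)phenyl]propan-1-ol F8.
   - Dess–Martin oxidation of F8 should give aldehyde 8.

3. Step 10. The hindered, basic aryllithium may enolise the aldehyde, which epimerises C3 or expels the aryloxide, and the aldehyde may degrade before use. The fallback forms C4–C6' at the carboxylic oxidation level and so avoids the aldehyde. It sets out from 7 and 13 and comes back at 15. Aryllithium 14, made as in step 10, is added to ester 7 in THF at −78 °C; the lithium hemiketal should persist until the quench, and the two ortho benzyloxy groups should prevent a second addition. This should give the ketone (2R,3R)-2-(benzyloxy)-3-[3,5-bis(benzyloxy)phenoxy]-1-[(2R,3S)-3,5,7-tris(benzyloxy)-8-bromo-2-[3,4,5-tris(benzyloxy)phenyl]chroman-6-yl]-3-[3,4,5-tris(benzyloxy)phenyl]propan-1-one F9. NaBH4 in THF–MeOH at −40 °C should then reduce F9 to carbinol 15, either epimer being usable.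

**Further compounds**

F1 | step 11 | 5,7,3',4',5'-penta-O-benzyl-4β-(2-ethoxyethoxy)-(+)-gallocatechin | c1ccccc1COc1cc(OCc2ccccc2)c2c(c1)O[C@H](c1cc(OCc3ccccc3)c(OCc3ccccc3)c(OCc3ccccc3)c1)[C@@H](O)[C@H]2OCCOCC
F2 | step 11 | 3,5,7,3',4',5'-hexa-O-benzyl-4β-(2-ethoxyethoxy)-(+)-gallocatechin | c1ccccc1COc1cc(OCc2ccccc2)c2c(c1)O[C@H](c1cc(OCc3ccccc3)c(OCc3ccccc3)c(OCc3ccccc3)c1)[C@@H](OCc1ccccc1)[C@H]2OCCOCC
F3 | step 3 | (E)-3-[3,4,5-tris(benzyloxy)phenyl]prop-2-en-1-ol | OC/C=C/c1cc(OCc2ccccc2)c(OCc2ccccc2)c(OCc2ccccc2)c1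
F4 | step 3 | [(2S,3S)-3-[3,4,5-tris(benzyloxy)phenyl]oxiran-2-yl]methanol | OC[C@@H]1O[C@H]1c1cc(OCc2ccccc2)c(OCc2ccccc2)c(OCc2ccccc2)c1
F5 | step 3 | (2S,3R)-3-[3,5-bis(benzyloxy)phenoxy]-3-[3,4,5-tris(benzyloxy)phenyl]propane-1,2-diol | OC[C@H](O)[C@H](Oc1cc(OCc2ccccc2)cc(OCc2ccccc2)c1)c1cc(OCc2ccccc2)c(OCc2ccccc2)c(OCc2ccccc2)c1
F6 | step 3 | (2S,3R)-1-(tert-butyldiphenylsilyloxy)-3-[3,5-bis(benzyloxy)phenoxy]-3-[3,4,5-tris(benzyloxy)phenyl]propan-2-ol | CC(C)(C)[Si](c1ccccc1)(c1ccccc1)OC[C@H](O)[C@H](Oc1cc(OCc2ccccc2)cc(OCc2ccccc2)c1)c1cc(OCc2ccccc2)c(OCc2ccccc2)c(OCc2ccccc2)c1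
F7 | step 3 | (2S,3R)-2-(benzyloxy)-1-(tert-butyldiphenylsilyloxy)-3-[3,5-bis(benzyloxy)phenoxy]-3-[3,4,5-tris(benzyloxy)phenyl]propane | CC(C)(C)[Si](c1ccccc1)(c1ccccc1)OC[C@H](OCc1ccccc1)[C@H](Oc1cc(OCc2ccccc2)cc(OCc2ccccc2)c1)c1cc(OCc2ccccc2)c(OCc2ccccc2)c(OCc2ccccc2)c1
F8 | step 3 | (2S,3R)-2-(benzyloxy)-3-[3,5-bis(benzyloxy)phenoxy]-3-[3,4,5-tris(benzyloxy)phenyl]propan-1-ol | OC[C@H](OCc1ccccc1)[C@H](Oc1cc(OCc2ccccc2)cc(OCc2ccccc2)c1)c1cc(OCc2ccccc2)c(OCc2ccccc2)c(OCc2ccccc2)c1
F9 | step 10 | (2R,3R)-2-(benzyloxy)-3-[3,5-bis(benzyloxy)phenoxy]-1-[(2R,3S)-3,5,7-tris(benzyloxy)-8-bromo-2-[3,4,5-tris(benzyloxy)phenyl]chroman-6-yl]-3-[3,4,5-tris(benzyloxy)phenyl]propan-1-one | c1ccccc1COc1cc(OCc2ccccc2)cc(c1)O[C@H](c1cc(OCc2ccccc2)c(OCc2ccccc2)c(OCc2ccccc2)c1)[C@@H](OCc1ccccc1)C(=O)c1c(OCc2ccccc2)c(Br)c2c(c1OCc1ccccc1)C[C@H](OCc1ccccc1)[C@@H](c1cc(OCc3ccccc3)c(OCc3ccccc3)c(OCc3ccccc3)c1)O2
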